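The constants were chosen freely; no experiment stands behind them.

Uncatalysed product, target and second product all take the same reagent, so in this flask the amount of uncatalysed product depends on how the reagent is shared.

starting material 0.50 M (fed, over 6.0 s); second substrate 1.00 M; reagent 0.500 M; protic impurity 0.0500 M; free catalyst 2.5 mM; time 2.0 min

- at 2.0 min, what has stopped the reaction, if anything has (all of the starting material has reacted / it is still moving / forward and back rates have come level / no working catalyst is left / the reagent has run out first)
- how much of the starting material has reacted by 2.0 min
- how much target there is at 2.0 min, in percent of the starting material charged
- how much uncatalysed product there is at 2.0 min, in percent of the starting material charged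

    reagent + catalyst intermediate B → free catalyst + second product (k1 = 49 /M/s)
    second substrate + free catalyst ⇌ catalyst intermediate B (K2 = 180 /M, k2 = 1900 /M/s)
    reagent + free catalyst + target → free catalyst + over-reaction product (k3 = 460 /M²/s)
    starting material + protic impurity → quenched substrate (k4 = 1.6 /M/s)
    starting material + reagent → uncatalysed product (k5 = 0.11 /M/s)
    starting material + free catalyst ⇌ catalyst intermediate A (K6 = 11 /M, k6 = 78 /M/s)
    reagent + catalyst intermediate A → free catalyst + target (k7 = 890 /M/s)

Binding constant times second substrate comes to 180, so nearly all the catalyst rests as catalyst intermediate B, the resting state. That intermediate consumes reagent with rate constant 49 /M/s, which on the whole catalyst charge is a pseudo-first-order constant of 0.122 /s. The direct reaction with starting material, at A molar, consumes reagent at 0.11 /M/s times A. The two are level at the crossover concentration X, the concentration of starting material at which direct and catalysed loss of reagent are equal, 1.11 M, and of the reagent lost by these two ways, the share going to uncatalysed product is A/(A+X).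

Taking the charge of protic impurity off the starting material leaves 0.450 M, because at that concentration the impurity's half-life of 0.963 s is short against 2.0 min. Held at that value, A gives a share of 28.8%, and since reagent and starting material are charged alike, the same figure of the charge as uncatalysed product.

The weak link is A itself. The reagent's lifetime, 5.81 s, is about as long as the feed of 6.0 s, so the reagent burns while the starting material is still arriving. We reforge it in two stages. During the feed we take A as half its final value, so the reagent decays at 0.147 /s, 41.3% survives, and 0.0493 M of uncatalysed product forms. After the feed we put A at 0.401 M and hold it there, and the surviving reagent yields 0.0547 M more. We commit to 20.8% uncatalysed product, counting all the reagent as used, since its lifetime is short against 2.0 min. Conversion is then 30.8% plus the target, which we have not reckoned.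

The forecast reads the reagent has run out first, with 34% conversion, 4.8% target and 19% uncatalysed product, below our figure, on the ground that “the reagent is gone within a minute or so”.

The flask gives the reagent has run out first, with 31.7% conversion, 3.45% target and 18.2% uncatalysed product.

In this flask, reagent fell to 41.7% of its charge by the end of the feed at 0.100 min, with catalyst intermediate B at 98.3% of the catalyst. By 1.00 min reagent stood at 0% and starting material at 68.3%, and the largest change over the second half of the time was 0 percentage points. After the feed, the mean of A at its two ends was 0.377 M, so X gives a share of 25.3% and 10.5% of the charge, where the flask made 10 points. With 0.0043 M of free catalyst, X becomes 1.92 M, up by a factor 1.73, and that neighbour's uncatalysed product is lower by a factor 1.84, at 9.90%.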